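**Retrosynthetic overview**

1. The tiglate on O19 is attached last; the C13 carbinol comes from a C12–C13 bond made by lithiation–borylation of a C12 boronic ester with an (S)-but-3-en-2-yl carbamate. The C12 boron derives from a C9 vinyl group (C11=C12), and that from a C11 amide.
2. The C4 quaternary centre is made on the finished trans-decalin by α-face methylation of the C19 ester enolate.
3. Both rings form in one radical cascade from an acyclic chain: a C5 radical closes ring A first (C5–C10, 6-exo-trig onto a C9=C10 enamide), and the resulting C9 radical closes ring B (C8–C9, 6-exo-dig onto a C8≡C17 alkyne).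
4. The cascade precursor comes from an auxiliary-controlled syn-aldol of a C4 enolate with pent-4-ynal (sets C4, supplies the C5–O radical trigger), after a Horner–Wadsworth–Emmons reaction on 6-oxoheptanoic acid.
5. Enabling feature: the exocyclic C8=C17 methylene of ring B lies next to C9, and C9 is flanked by the quaternary C10 (angular methyl) and by C11. An amide-stabilised C9 radical therefore arises by attack at C10, and a terminal alkyne turns its 6-exo-dig closure directly into the C8(=CH2) unit; C19 on C4 is the stereochemical lever.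

Key step: step 6

**Remarks**

- The target is taken as the normal-labdane enantiomer drawn, (13R)-13-hydroxylabda-8(17),14-dien-19-yl tiglate.
- Labdane numbering (C1–C20) is used for all intermediates, including the acyclic ones: C19 is the ester carbon on C4, C11 the amide carbon on C9, C17 the terminal alkyne carbon.
- Step 1 is expected to give mainly the E enamide. The Z isomer need not be removed, because both give the same C9 radical in step 6; structures are drawn as E.
- Pent-4-ynal and (S)-but-3-en-2-ol are assumed to be purchased.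

**Route**

Step 1
Reactants: 1 6-oxoheptanoic acid; 2 diethyl {2-[methoxy(methyl)amino]-2-oxoethyl}phosphonate
Product: 3 (E)-8-[methoxy(methyl)amino]-6-methyl-8-oxooct-6-enoic acid
Conditions: NaH (2.3 equiv), THF, 0 → 65 °C; then aq. HCl
Reagents that add atoms: none
Why: Horner–Wadsworth–Emmons olefination of the methyl ketone by the amide-stabilised phosphonate carbanion (the sodium carboxylate is inert) should give the trisubstituted enamide, mainly as the E isomer.

Step 2
Reactants: 3 enamide acid; 4 (R)-4-benzyl-1,3-oxazolidin-2-one
Product: 6 (R)-4-benzyl-3-{(E)-8-[methoxy(methyl)amino]-6-methyl-8-oxooct-6-enoyl}-1,3-oxazolidin-2-one, via mixed pivalic anhydride 5 (not isolated)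
Conditions: t-BuCOCl, Et3N, THF, −20 °C; then 4, LiCl, −20 °C → rt
Reagents that add atoms: none
Why: N-acylation of the oxazolidinone through the mixed pivalic anhydride is a standard way to load this auxiliary and leaves the N-methoxy-N-methylamide untouched.

Step 3
Reactants: 6 N-acyl oxazolidinone; 7 pent-4-ynal
Product: 9 syn-aldol adduct (R)-4-benzyl-3-[(2R,3S)-3-hydroxy-2-{(E)-6-[methoxy(methyl)amino]-4-methyl-6-oxohex-4-en-1-yl}hept-6-ynoyl]-1,3-oxazolidin-2-one, via boron enolate 8 (not isolated)
Conditions: n-Bu2BOTf, i-Pr2NEt, CH2Cl2, −78 → 0 °C; 7, −78 → 0 °C; then pH 7 buffer, MeOH, 30% H2O2, 0 °C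
Reagents that add atoms: none
Why: Evans syn-aldol reaction, in which the Z boron enolate reacts through a closed chair transition state on the face opposite the benzyl group, setting C4 as R (the centre that later steers both ring closures) and C5 as S (a carbinol that serves only as radical precursor).

Step 4
Reactants: 9 syn-aldol adduct
Product: 10 methyl (2R,3S)-3-hydroxy-2-{(E)-6-[methoxy(methyl)amino]-4-methyl-6-oxohex-4-en-1-yl}hept-6-ynoate
Conditions: MeMgBr, MeOH, CH2Cl2, 0 °C; then aq. NH4Cl
Reagents that add atoms: methanol, CO
Why: Chelation-assisted transesterification of the β-hydroxy imide with bromomagnesium methoxide should release the methyl ester needed in step 7 without retro-aldol cleavage or epimerisation at C4, and returns the auxiliary.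

Step 5
Reactants: 10 β-hydroxy ester
Product: 11 methyl (2R,3S)-2-{(E)-6-[methoxy(methyl)amino]-4-methyl-6-oxohex-4-en-1-yl}-3-[(phenoxycarbonothioyl)oxy]hept-6-ynoate
Conditions: PhOC(S)Cl, pyridine, DMAP (cat.), CH2Cl2, 0 °C → rt
Reagents that add atoms: O-phenyl chlorothionoformate, S=C(Cl)Oc1ccccc1
Why: Acylation of the secondary alcohol to the O-aryl thionocarbonate under weakly basic conditions installs the radical leaving group of a Barton–McCombie deoxygenation without β-elimination.

Step 6
Reactants: 11 thionocarbonate
Product: 15 bicyclic amide ester (trans-decalin with C8=C17 methylene; 4β-H; 5α-H; 9α-H; 10β-CH3), via C5 radical 12 (not isolated), via monocyclic C9 radical 13 (not isolated), via vinyl radical 14 (not isolated)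
Conditions: n-Bu3SnH, AIBN (both by syringe pump over 10 h), PhMe (0.003 M), 100 °C
Reagents that add atoms: none
Why: Bu3Sn• adds to the thiocarbonyl sulfur and the C5–O bond fragments (Barton–McCombie-type radical generation) to give secondary radical 12, which adds 6-exo-trig to C10, the β-carbon of the unsaturated amide, closing ring A and leaving the amide-stabilised C9 radical 13; this closes ring B 6-exo-dig onto the terminal alkyne at C8, and vinyl radical 14 takes hydrogen from Bu3SnH to give the C8=C17 methylene. The closest known reaction type is the stannane-mediated tandem radical cyclisation of a thiocarbonyl or halide precursor onto an enoate and then onto an alkyne. Ring A closes 6-exo-trig through a chair-like transition state, and ring B closes 6-exo-dig, which is possible because the C6 and C9 arms end up trans-diequatorial on ring A. C5 and C10 are controlled by the C4 stereocentre: the ester sits equatorial, the C6 chain on the radical carbon and the acceptor alkene (C9) also take equatorial positions, so the C10 methyl is forced axial and trans to H5, which should translate (R)-C4 into the natural 5α-H/10β-CH3 series; C9 is set in the second closure with the amide pseudo-equatorial (β) and H9 α. The step needs ring closure to outrun hydrogen transfer and needs attack at the hindered C10: slow addition at high dilution keeps the stannane concentration low, conjugation with the amide directs the nucleophilic alkyl radical to C10 and not to C9 (7-endo), and the terminal alkyne directs the electrophilic C9 radical to C8 (exo).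

Step 7
Reactants: 15 bicyclic amide ester
Product: 17 C4-methylated amide ester (4α-CH3 equatorial; 19-CO2Me axial), via lithium ester enolate 16 (not isolated)
Conditions: LiN(i-Pr)2, THF, −78 °C; then MeI, DMPU, −78 → −30 °C
Reagents that add atoms: iodomethane, CI
Why: Enolate alkylation, in which the ester α-hydrogen at C4 should be removed in preference to the less acidic and more hindered amide α-hydrogen at C9, and MeI should enter from the α (equatorial) face anti to the axial C10 methyl, as in known C4 alkylations of decalin 19-oates.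

Step 8
Reactants: 17 C4-methylated amide ester
Product: 18 aldehyde methyl 11-oxo-12,13,14,15,16-pentanorlabd-8(17)-en-19-oate
Conditions: i-Bu2AlH, THF, −78 °C; then aq. potassium sodium tartrate
Reagents that add atoms: none
Why: Partial reduction of the N-methoxy-N-methylamide through its chelated tetrahedral aluminium intermediate should give the aldehyde, while the neopentyl, axial C19 ester is too hindered to react at −78 °C.

Step 9
Reactants: 18 aldehyde
Product: 19 diene ester methyl 13,14,15,16-tetranorlabda-8(17),11-dien-19-oate
Conditions: Ph3PCH3Br, KN(SiMe3)2, THF, 0 °C; then 18, −78 → 0 °C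
Reagents that add atoms: methyltriphenylphosphonium bromide, C[P+](c1ccccc1)(c1ccccc1)c1ccccc1.[Br-]
Why: Wittig methylenation with the non-stabilised ylide at low temperature should convert C11=O into the C11=C12 vinyl group before the α-stereocentre C9 can epimerise.

Step 10
Reactants: 19 diene ester
Product: 20 boronic ester methyl 12-(4,4,5,5-tetramethyl-1,3,2-dioxaborolan-2-yl)-13,14,15,16-tetranorlabd-8(17)-en-19-oate
Conditions: pinacolborane, [Ir(cod)Cl]2 (1.5 mol %), dppm (3 mol %), CH2Cl2, rt
Reagents that add atoms: pinacolborane, CC1(C)OBOC1(C)C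
Why: Iridium-catalysed anti-Markovnikov hydroboration with pinacolborane is selective for the monosubstituted vinyl group over the 1,1-disubstituted C8=C17 methylene and places boron on C12.

Step 11
Reactants: 21 (S)-but-3-en-2-ol; 22 N,N-diisopropylcarbamoyl chloride
Product: 23 (S)-but-3-en-2-yl N,N-diisopropylcarbamate
Conditions: NaH, THF, 0 °C → reflux
Reagents that add atoms: none
Why: O-carbamoylation of the sodium alkoxide proceeds with retention at carbon and installs the group that directs α-lithiation and later leaves in the 1,2-shift.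

Step 12
Reactants: 20 boronic ester; 23 (S)-carbamate
Product: 27 methyl (13R)-13-hydroxylabda-8(17),14-dien-19-oate, via lithiated carbamate 24 (not isolated), via lithium boronate complex 25 (not isolated), via tertiary allylic boronic ester 26 (not isolated)
Conditions: 23, s-BuLi, TMEDA, Et2O, −78 °C; then 20, −78 °C → rt; then aq. NaOH, 30% H2O2, THF, 0 °C → rt
Reagents that add atoms: hydrogen peroxide, OO
Why: Lithiation–borylation (1,2-metallate rearrangement of a boronate complex, then C–B oxidation), in which deprotonation and trapping by the boronic ester at the α-carbon are expected to occur with retention, the primary C12 group migrates to C13 antiperiplanar to the carbamate with inversion, and oxidation occurs with retention, so that the S carbamate should deliver 13R.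

Step 13
Reactants: 27 hydroxy ester
Product: 28 (13R)-labda-8(17),14-diene-13,19-diol
Conditions: LiAlH4, THF, 0 → 50 °C; then aq. NaOH
Reagents that add atoms: none
Why: Hydride reduction of the hindered axial ester gives the neopentyl primary alcohol, while the isolated alkenes and the tertiary allylic alkoxide are inert.

Step 14
Reactants: 28 diol; 29 (E)-2-methylbut-2-enoyl chloride (tigloyl chloride)
Product: 30 (13R)-13-hydroxylabda-8(17),14-dien-19-yl (E)-2-methylbut-2-enoate
Conditions: pyridine, DMAP (cat.), CH2Cl2, 0 °C → rt
Reagents that add atoms: none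
Why: DMAP-catalysed O-acylation should discriminate the primary C19 hydroxyl from the tertiary allylic C13 hydroxyl, and the E geometry of the tigloyl unit is retained.

**Compound list**

1 | 6-oxoheptanoic acid | CC(=O)CCCCC(=O)O | starting material
2 | diethyl {2-[methoxy(methyl)amino]-2-oxoethyl}phosphonate | CCOP(=O)(CC(=O)N(C)OC)OCC | starting material
3 | (E)-8-[methoxy(methyl)amino]-6-methyl-8-oxooct-6-enoic acid | OC(=O)CCCC/C(C)=C/C(=O)N(C)OC | intermediate
4 | (R)-4-benzyl-1,3-oxazolidin-2-one | O=C1N[C@H](Cc2ccccc2)CO1 | starting material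
5 | mixed anhydride of 3 with pivalic acid (forms in the flask) | CC(C)(C)C(=O)OC(=O)CCCC/C(C)=C/C(=O)N(C)OC | intermediate
6 | (R)-4-benzyl-3-{(E)-8-[methoxy(methyl)amino]-6-methyl-8-oxooct-6-enoyl}-1,3-oxazolidin-2-one | O=C(CCCC/C(C)=C/C(=O)N(C)OC)N1C(=O)OC[C@H]1Cc1ccccc1 | intermediate
7 | pent-4-ynal | C#CCCC=O | starting material
8 | (Z)-di-n-butylboron enolate of 6 (forms in the flask) | CCCCB(CCCC)O/C(=C\CCC/C(C)=C/C(=O)N(C)OC)N1C(=O)OC[C@H]1Cc1ccccc1 | intermediate
9 | (R)-4-benzyl-3-[(2R,3S)-3-hydroxy-2-{(E)-6-[methoxy(methyl)amino]-4-methyl-6-oxohex-4-en-1-yl}hept-6-ynoyl]-1,3-oxazolidin-2-one | O=C([C@H](CCC/C(C)=C/C(=O)N(C)OC)[C@@H](O)CCC#C)N1C(=O)OC[C@H]1Cc1ccccc1 | intermediate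
10 | methyl (2R,3S)-3-hydroxy-2-{(E)-6-[methoxy(methyl)amino]-4-methyl-6-oxohex-4-en-1-yl}hept-6-ynoate | COC(=O)[C@H](CCC/C(C)=C/C(=O)N(C)OC)[C@@H](O)CCC#C | intermediate
11 | methyl (2R,3S)-2-{(E)-6-[methoxy(methyl)amino]-4-methyl-6-oxohex-4-en-1-yl}-3-[(phenoxycarbonothioyl)oxy]hept-6-ynoate | COC(=O)[C@H](CCC/C(C)=C/C(=O)N(C)OC)[C@@H](OC(=S)Oc1ccccc1)CCC#C | intermediate
12 | acyclic secondary radical at C5, C4 stereocentre (S) intact (forms in the flask) | COC(=O)[C@H](CCC/C(C)=C/C(=O)N(C)OC)[CH]CCC#C | intermediate
13 | ring A closed: cyclohexane with C4 ester, C5 but-3-ynyl, C10 methyl and an amide-stabilised radical at C9 (forms in the flask) | CON(C)C(=O)[CH][C@@]1(C)CCC[C@@H](C(=O)OC)[C@@H]1CCC#C | intermediate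
14 | trans-decalin with exocyclic vinyl radical at C17 (forms in the flask) | CON(C)C(=O)[C@H]1C(=[CH])CC[C@H]2[C@H](C(=O)OC)CCC[C@]12C | intermediate
15 | trans-decalin (labdane numbering): C4 with H (β) and CO2Me (α, equatorial); H5 α; C10 CH3 β; C9 with H (α) and C(=O)N(OMe)Me (β, equatorial); C8=C17 exocyclic methylene | CON(C)C(=O)[C@H]1C(=C)CC[C@H]2[C@H](C(=O)OC)CCC[C@]12C | intermediate
16 | lithium enolate of the C19 ester of 15, C4=C19 (forms in the flask) | CON(C)C(=O)[C@H]1C(=C)CC[C@H]2C(=C([O-])OC)CCC[C@]12C.[Li+] | intermediate
17 | as 15 but C4 quaternary: CH3 α (equatorial), CO2Me β (axial, C19) | CON(C)C(=O)[C@H]1C(=C)CC[C@H]2[C@@](C)(C(=O)OC)CCC[C@]12C | intermediate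
18 | methyl 11-oxo-12,13,14,15,16-pentanorlabd-8(17)-en-19-oate (9β-CHO, 9α-H) | O=C[C@H]1C(=C)CC[C@H]2[C@@](C)(C(=O)OC)CCC[C@]12C | intermediate
19 | methyl 13,14,15,16-tetranorlabda-8(17),11-dien-19-oate (9β-vinyl) | C=C[C@H]1C(=C)CC[C@H]2[C@@](C)(C(=O)OC)CCC[C@]12C | intermediate
20 | methyl 12-(4,4,5,5-tetramethyl-1,3,2-dioxaborolan-2-yl)-13,14,15,16-tetranorlabd-8(17)-en-19-oate | CC1(C)OB(CC[C@H]2C(=C)CC[C@H]3[C@@](C)(C(=O)OC)CCC[C@]23C)OC1(C)C | intermediate
21 | (S)-but-3-en-2-ol | C=C[C@H](C)O | starting material
22 | N,N-diisopropylcarbamoyl chloride | CC(C)N(C(C)C)C(=O)Cl | starting material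
23 | (S)-but-3-en-2-yl N,N-diisopropylcarbamate | C=C[C@H](C)OC(=O)N(C(C)C)C(C)C | intermediate
24 | α-lithiated carbamate, Li in place of the carbinol H (forms in the flask) | C=C[C@]([Li])(C)OC(=O)N(C(C)C)C(C)C | intermediate
25 | lithium boronate complex of 24 and 20, boron on C13 (forms in the flask) | C=C[C@]([B-]1(CC[C@H]2C(=C)CC[C@H]3[C@@](C)(C(=O)OC)CCC[C@]23C)OC(C)(C)C(C)(C)O1)(C)OC(=O)N(C(C)C)C(C)C.[Li+] | intermediate
26 | tertiary allylic boronic ester, methyl 13-(pinacolboryl)labda-8(17),14-dien-19-oate (forms in the flask) | C=C[C@@](B1OC(C)(C)C(C)(C)O1)(C)CC[C@H]2C(=C)CC[C@H]3[C@@](C)(C(=O)OC)CCC[C@]23C | intermediate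
27 | methyl (13R)-13-hydroxylabda-8(17),14-dien-19-oate | C=C[C@](C)(O)CC[C@H]1C(=C)CC[C@H]2[C@@](C)(C(=O)OC)CCC[C@]12C | intermediate
28 | (13R)-labda-8(17),14-diene-13,19-diol | C=C[C@](C)(O)CC[C@H]1C(=C)CC[C@H]2[C@@](C)(CO)CCC[C@]12C | intermediate
29 | (E)-2-methylbut-2-enoyl chloride (tigloyl chloride) | C/C=C(\C)C(=O)Cl | starting material
30 | (13R)-13-hydroxylabda-8(17),14-dien-19-yl (E)-2-methylbut-2-enoate | C=C[C@](C)(O)CC[C@H]1C(=C)CC[C@H]2[C@@](C)(COC(=O)/C(C)=C/C)CCC[C@]12C | target

**Step count**

Total: 14 steps. Longest linear sequence: 13 steps (steps 1–10 and 12–14); step 11 prepares the carbamate separately.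

**Steps most likely to fail**

1. Step 6. Hydrogen transfer from the stannane, or a 1,5-hydrogen shift from the allylic C1 position, may outrun the 6-exo attack of the C5 radical on the hindered C10, and the C9 radical may be reduced before it closes onto the alkyne. The fallback sets out from 10 and comes back at 15, replacing the reductive chain by an iodine-atom-transfer cascade in which no hydride donor is present. Iodination of 10 (I2, PPh3, imidazole) should give the secondary iodide with inversion at C5, methyl (2S,3R)-3-iodo-2-{(E)-6-[methoxy(methyl)amino]-4-methyl-6-oxohex-4-en-1-yl}hept-6-ynoate F1. Under (n-Bu3Sn)2 (cat.), hν, PhH, 80 °C the same two ring closures should run as an atom-transfer chain in which uncyclised radicals are only returned to their iodides, and the final vinyl radical takes iodine from F1 to give the bicyclic vinyl iodide F2 (C17 iodide of 15). Reductive removal of the vinylic iodine (n-Bu3SnH, AIBN) then gives 15.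

2. Step 12. The lithiated allylic carbamate may be borylated at the γ-carbon, may lose configuration before trapping, or the hindered boronate may be slow in the 1,2-shift. The fallback sets out from 20 and comes back at 27, building C13 by asymmetric epoxidation instead. Treatment of 20 with KHF2 should give the potassium trifluoroborate F3. Suzuki–Miyaura coupling (PdCl2(dppf), Cs2CO3, PhMe/H2O) with (E)-3-iodobut-2-en-1-ol F4 (from but-2-yn-1-ol by stannylcupration and iodinolysis) should give the (E)-allylic alcohol methyl (13E)-15-hydroxylabda-8(17),13-dien-19-oate F5. Sharpless asymmetric epoxidation (Ti(Oi-Pr)4, D-(−)-diethyl tartrate, t-BuOOH) should give the (13R,14R)-epoxy alcohol F6. Iodination (I2, PPh3, imidazole) gives the epoxy iodide F7, and reductive opening with Zn in EtOH gives 27 with the C13–O bond untouched.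

3. Step 7. The base may remove the C9 hydrogen (α to the amide and allylic) instead of the C4 hydrogen, which would lead to methylation at C9 or to migration of the exocyclic double bond into conjugation. The fallback sets out from 15 and comes back at 19, removing the competing acidic site before the alkylation. Chemoselective reduction of the amide with Cp2Zr(H)Cl in THF should give the aldehyde with the C4–H ester intact, F8. Wittig methylenation (Ph3PCH3Br, KN(SiMe3)2) should give the vinyl ester F9, in which the ester α-hydrogen is the only acidic site. Methylation with LiN(i-Pr)2 and MeI from the α-face then gives 19.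

**Further compounds**

F1 | step 6 | methyl (2S,3R)-3-iodo-2-{(E)-6-[methoxy(methyl)amino]-4-methyl-6-oxohex-4-en-1-yl}hept-6-ynoate | COC(=O)[C@H](CCC/C(C)=C/C(=O)N(C)OC)[C@H](I)CCC#C
F2 | step 6 | bicyclic vinyl iodide, 15 with C8=C17H–I (E/Z mixture) | CON(C)C(=O)[C@H]1C(=CI)CC[C@H]2[C@H](C(=O)OC)CCC[C@]12C
F3 | step 12 | potassium trifluoroborate corresponding to 20 | [K+].F[B-](F)(F)CC[C@H]1C(=C)CC[C@H]2[C@@](C)(C(=O)OC)CCC[C@]12C
F4 | step 12 | (E)-3-iodobut-2-en-1-ol | C/C(I)=C\CO
F5 | step 12 | methyl (13E)-15-hydroxylabda-8(17),13-dien-19-oate | OC/C=C(\C)CC[C@H]1C(=C)CC[C@H]2[C@@](C)(C(=O)OC)CCC[C@]12C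
F6 | step 12 | methyl (13R,14R)-13,14-epoxy-15-hydroxylabd-8(17)-en-19-oate | OC[C@H]1O[C@]1(C)CC[C@H]2C(=C)CC[C@H]3[C@@](C)(C(=O)OC)CCC[C@]23C
F7 | step 12 | methyl 13,14-epoxy-15-iodolabd-8(17)-en-19-oate (epoxide as in F6) | IC[C@H]1O[C@]1(C)CC[C@H]2C(=C)CC[C@H]3[C@@](C)(C(=O)OC)CCC[C@]23C
F8 | step 7 | aldehyde from 15 with the C4–H ester intact (C4: H β, CO2Me α) | O=C[C@H]1C(=C)CC[C@H]2[C@H](C(=O)OC)CCC[C@]12C
F9 | step 7 | 9β-vinyl ester with C4–H (C4: H β, CO2Me α) | C=C[C@H]1C(=C)CC[C@H]2[C@H](C(=O)OC)CCC[C@]12C
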